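Does the same charge of starting material make more product in 25 min when fed in, as in alpha, or when all present from the start, as in delta?

| flask | starting material | enzyme | remark | time |
|---|---|---|---|---|
| green | 0.035 M (fed, over 25 min) | 0.049 mol% | run made earlier; the fed solution adds 0.25 times the starting volume |  |
| red | 0.053 M (fed, over 25 min) | 0.049 mol% | run made earlier; the fed solution adds 0.25 times the starting volume |  |
| violet | 0.071 M (fed, over 25 min) | 0.074 mol% | run made earlier; the fed solution adds 0.25 times the starting volume |  |
| alpha | 0.071 M (fed, over 25 min) | 0.049 mol% | the fed solution adds 0.25 times the starting volume | 25 min |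
| delta | 0.071 M | 0.049 mol% | everything together at the start, the whole solution of starting material included, so that from the start the volume is larger by 0.25 times the starting volume | 25 min |

- green (time / min: product / %, starting material / %): 1.33: 1.2, 6.0; 4.00: 0, 15.4; 8.00: 1.7, 29.9; 10.0: 0.9, 39.0; 15.0: 6.6, 54.5
- red (time / min: product / %, starting material / %): 3.00: 0.9, 11.8; 6.00: 1.3, 23.0; 10.0: 3.6, 36.2; 12.0: 5.4, 43.6; 15.0: 5.6, 51.5
- violet (time / min: product / %, starting material / %): 1.33: 0.5, 4.5; 2.50: 0, 8.1; 4.00: 2.1, 15.5; 8.00: 4.1, 29.3; 15.0: 8.7, 50.2

(standard deviation of a reading: 1 percentage point)

* the winner by amount of product, in percent of the starting material charged; "neither" if no more than 2 percentage points parts them (alpha / delta / neither)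
* how much product is there at the end, in percent of the starting material charged: alpha
* how much product is there at the end, in percent of the starting material charged: delta

- charges are per starting volume, the dose included; the dosed solution carries all of it
- percentages count the whole charge, also what has not yet gone in

I reckoned from green and red, which share a loading. At 15.0 min they held 6.6% and 5.6% of product over 54.5% and 51.5% of starting material. That material had risen about linearly from nothing, so its time integral was half the last reading times the time. Pooled, this gave 0.0153 min⁻¹, which I called k', the pseudo-first-order constant: product formed per minute per unit of starting material present. Violet, scaled to the same loading, read 0.0153 min⁻¹.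

At this scatter the product columns did not tell a line from a curve, so I bracketed. For my ceiling I let the rate follow [starting material] throughout. Delta then came by my reckoning to k't = 38.2%, or 31.9% once depletion was counted, and alpha to 16.9%. For my floor I took saturation, carrying the mean pace of green and red to 25 min, which gave 10.2% for either flask. Red had reached 0.0237 M, while delta starts higher, at 0.0568 M. I therefore expected delta ahead, and level with alpha at the floor.

The forecast said neither, with 9.3% for alpha and 10% for delta, holding that “the enzyme is essentially saturated”. Both numbers stood at my floor, within the scatter.

The simulation gave delta the win, with 13.8% for alpha and 20.0% for delta, each above my floor and below its ceiling of 16.9% and 31.9%.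

    starting material + enzyme → product + enzyme, rate k1*[starting material]*[enzyme]/(1 + ([starting material]/Km1) + ([product]/Kp1)) (40.0 mM, 0.0870 M, k = 1600 L mol⁻¹ min⁻¹)
    2 enzyme ⇌ resting dimer, settled at all times (K = 34000 L mol⁻¹)
    2 starting material → homo dimer A (k = 0.130 L mol⁻¹ min⁻¹)
    2 starting material → homo dimer B (k = 2.00 × 10⁻⁴ L mol⁻¹ min⁻¹)

Read from the amounts at 12.5 min and 25.0 min, k' was 0.0134 min⁻¹ in alpha and 0.0104 min⁻¹ in delta. For a neighbour flask, alpha with 0.02 mol% of enzyme, k' scaled by loading is 0.00626 min⁻¹, and the first-order reckoning gives 7.44%. That flask gave 7.68%, with 66.2% of its catalyst as enzyme against 50.9% in alpha.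

The readings come from a simulation with constants of no real substance, and the scatter is random.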